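## Structural features

The target is a cis-fused eremophilane decalin. Ring A (C1–C5, C10) and ring B (C5–C10) share the C5–C10 bond, C5 is quaternary with the angular methyl, and H-10 lies on the face of the C4 and C5 methyls (called β below). Five stereocentres run unbroken from C3 (tiglate, α) through C4 (methyl, β), C5 and C10 to C9 (senecioate, β). The sixth, C7 (isopropenyl, β), lies beyond the C8 ketone; the C3 oxygen is trans to the C4 methyl and the two methyls are cis. In the chair–chair form with the C5 methyl axial on ring A, the C3 ester, C4 methyl, C7 isopropenyl and C9 ester are all equatorial. C7 and C9 (both α to the ketone) therefore have their thermodynamic configurations, while C4, C5 and C10 must be set kinetically. Fragile functions are the α-acyloxy ketone (enolisation can epimerise C9 or move the acyl group to O-8), the β,γ-unsaturated ketone (the isopropenyl double bond can slip into conjugation as C7=C11), and the senecioyl ester, which deconjugates through a vinylketene when over-activated. The real difficulty is the quaternary C5 wedged between the C4 stereocentre and the cis ring fusion, together with three differentiated oxygens at C3, C8 and C9. The key step exploits ring B: the C8 oxygen sits next to C7 with its three-carbon branch and the quaternary C5 lies across the ring (C5–C6–C7–C8). This is the "ortho" pattern of a Diels–Alder adduct between a diene C8=C9–C10=C5 embedded in ring A and oxygenated at C8, and an enone whose acetyl group becomes the isopropenyl group.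

## Logic of the disconnections

22 ⇒ 20 + 21. The C9–O acyl bond is cut first, because the α-acyloxy ketone is the most base-sensitive array and the five-carbon acyl group deconjugates easily, so both should appear only at the end. The gain is the ester-free ketol 20. The forward step must acylate a hindered alcohol next to a ketone without enolising it and without making a ketene from 21.

20 ⇒ 18 (through 19). The C9–O bond is cut. C9 is α to the C8 ketone, so its oxygen can come from an electrophilic oxidant and an enolate, and ring B then needs only the one oxygen the annulation provides. One stereocentre and one oxygen are removed. The forward step needs enolisation toward C9, not C7, and attack on the β-face; C4, axial on ring B, covers the α-face of C9.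

18 ⇒ 17. Only C7 changes (its C–H bond). With a cis ring fusion and an α oxygen at C3, 7β is the equatorial, thermodynamic arrangement, whereas the annulation delivers 7α. C7 therefore need not be controlled in the key step. The equilibration must follow both the C3 inversion and the cis fusion (before that the 7α epimer is the more stable) and must not move the isopropenyl double bond.

17 ⇒ 16. The C10–H bond (with a C9–H bond) is cut. Conjugate hydride addition to the enone sets the ring-fusion hydrogen, keeps the ketone at C8 and leaves C9 as a methylene for the later oxygenation. The demand is hydride delivery cis to the angular methyl. A 1,2-hydride shift in the α-epoxide of C9=C10 would set C10 intramolecularly, but it places the ketone at C9. Reduction of that ketone is expected from the convex β-face (9α-alcohol) and would cost two extra protecting-group steps, so that sequence was set aside.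

16 ⇒ 14 + 15. The C3–O bond is cut with inversion. The key step needs the C3 oxygen cis to the C4 methyl, the target has it trans, and an SN2 esterification with 15 corrects the configuration and installs the ester together. It is done at 14 on purpose: ring A is a locked chair there and the α-face of C3 is open. The demand is substitution rather than elimination at an axial carbinol.

14 ⇒ 13 ⇒ 12. These are functional-group changes only: the enone comes from the allylic alcohol, and both hydroxyls come from acetates. Both oxygens travel as the same ester, so one step frees both, and the allylic position alone distinguishes C8 from C3. The demand is an oxidant selective for allylic alcohols.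

12 ⇒ 11. The C11=C12 bond is cut; the isopropenyl group is the methylenated acetyl group of the dienophile. The forward step must be non-basic, because 11 is a β-acetoxy ketone with an epimerisable α-carbon.

11 ⇒ 9 + 10. The C5–C6 and C7–C8 bonds are cut (retro-[4+2]). This removes ring B, the quaternary centre and the carbon branch at once and leaves a monocyclic diene and a four-carbon enone. The forward step must react at a tetrasubstituted diene terminus with "ortho" regiochemistry and attack anti to the C4 methyl.

9 ⇒ 8 ⇒ 7 ⇒ 5 + 6. The two O–acyl bonds of 9 and then the C9=C10 bond are cut. The dienyl ester is the thermodynamic enol derivative of an enal made from 5 by two-carbon olefination with 6. The demand is enolisation toward C5 (tetrasubstituted alkene), not toward C1.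

5 ⇒ 4 ⇒ 3 ⇒ 2. The ketone is traced to one of two enantiotopic oxygens of a meso compound, so one enantiotopos-differentiating step supplies the absolute configuration of C3 and C4. The demand is an enzyme that tells the two ester groups of 3 apart.

2 ⇒ 1. Six C–H bonds are cut. The all-cis array of two methyls and two oxygens is what one-face hydrogenation of the arene gives. The demand is all-cis selectivity without C–O hydrogenolysis.

## Other disconnections considered

Alternative 1: The cut is C5–C6, traced through a [3,3] shift to a C3–C8 bond of a bicyclo[2.2.2]octene derived from a masked o-benzoquinone. In the forward step the potassium alkoxide of dienyl carbinol A1 (KH, 18-crown-6) undergoes an anionic oxy-Cope rearrangement. It breaks C3–C8, forms C5–C6 and closes ring B, and the C8 dienolate is protonated at C7 to give cis-decalin A2.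
- In its favour: the bridged template dictates the cis ring fusion, so C5 and C10 are set together in a stereospecific intramolecular step. A2 already has the C8 ketone, an oxygen at C9 (as ketal) and the intact isopropenyl group with C7 under thermodynamic control.
- Where it is better: on the ring fusion and on the regiochemistry of the C8/C9 oxygens. The chosen route relies on an intermolecular hydride addition for C10 and a regioselective enolisation for C9.
- Against it here: A2 has neither the C3 oxygen nor the C4 stereocentre. Converting C3=C4 into the trans oxygen/methyl pair (hydroboration has the right sense) must be done beside the more reactive isopropenyl alkene. The C9 ketal must be unmasked next to the C8 ketone and one carbonyl of the 1,2-dione reduced selectively. A1 comes from a racemic cycloaddition, so a resolution is needed, whereas the chosen plan takes its absolute configuration from one enzymatic step.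
- Step economy: about equal up to the decalin and worse after it. Overall the plans are of similar length, with the risk moved from the ring fusion (chosen plan) to ring A and the C9 carbonyl (alternative).

Alternative 2: The cuts are C4–C5 and C1–C10; ring A is annulated onto a ring B quinone. In the forward step silyloxydiene A4 adds endo to the methyl-bearing C5=C10 bond of quinone A3 under a chiral titanium Lewis acid made from BINOL and TiCl2(OiPr)2, giving cis-fused enedione A5.
- In its favour: one catalytic enantioselective step from two achiral partners sets the absolute configuration, the quaternary C5 and the cis fusion (the last through the suprafacial cycloaddition).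
- Where it is better or equal: it is better on step count to the bicycle and on how the fusion is secured. The C3 oxygen arrives at the ketone level, so it can be reduced instead of inverted, which is at least equal to the Mitsunobu step of the chosen route.
- Against it here: the endo geometry places the C4 methyl trans to the C5 methyl, so C4 must be epimerised through the C3 ketone, and that equilibrium is not clearly favourable. Ring B arrives with carbonyls at C6 and C9 and a vinylogous ester at C8. The C6 oxygen must go by the Stork–Danheiser transposition, the three-carbon branch must still be attached at C7, and the C9 ketone must be reduced to the β-alcohol beside the C8 carbonyl.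
- Comparison: the chosen plan gets the C7 branch and C8 oxygen directly from its cycloaddition and never has to tell two ring B carbonyls apart. The alternative has a shorter, firmer start and a longer, less certain finish.

Alternative 3: The cut is C4–C5 alone; ring A closes by intramolecular C-alkylation of a phenol that becomes ring B. In the forward step the phenoxide of mesylate A6 (KOtBu) attacks C4 through its para carbon with inversion (six-membered ring closure). This forms the quaternary C5 and leaves ring B as cross-conjugated dienone A7.
- In its favour: the C4 configuration is bought with lactic acid, the reagents are simple, the C8 and C9 oxygens come with the guaiacol-type ring, and C3 is at the ketone level.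
- Where it is equal or better: on reagent simplicity and on placement of the three oxygens.
- Against it here: the mesylate carbon is α to a ketone, so enolisation (loss of the C4 configuration) competes with alkylation. C-alkylation at a methyl-bearing para carbon competes with O-alkylation. A7 has no carbon at C7, and conjugate additions to its dienone go to C6. Both ring B double bonds (C6=C7 and the C9=C10 enol acetal) must be reduced with control of C10 and C9.
- Comparison: the uncertainty at C10 equals that of the conjugate reduction in the chosen plan. The alternative adds a C9 problem and several steps after its key step, whereas the chosen plan builds ring B with its substituents in place.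

Key step: step 8

Remarks on the chemistry (before the steps):
- Eremophilane numbering is used; β is the face of the C4 and C5 methyl groups.
- Stereochemical bookkeeping of the cycloadduct: endo addition anti to the C4 methyl puts the acetyl group α at C7 (cis to the C8 acetoxy group, trans to the angular methyl), opposite to the 7β-isopropenyl group of the target. C7 is therefore inverted in step 14 and C8 is oxidised, so only C5 of the three new centres is carried through as formed. An exo adduct would converge at 18 as well.
- Precursor design: the C3 oxygen of the diene is an acetate, not a bulky silyl ether. It stays equatorial in the diene, costs less in the 1,3-diaxial contact with the emerging angular methyl, and leaves with the C8 acetate in a single step.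
- Assumption: the lipase cleaves the ester on the R-configured carbinol carbon (the usual preference when the larger flanking group has CIP priority). Were the sense opposite, the same enzyme used for acetylation of 2 with vinyl acetate would give 4 directly.

Step 1
Reactants: 1 2,3-dimethylhydroquinone
Product: 2 meso-(1R,2S,3R,4S)-2,3-dimethylcyclohexane-1,4-diol (all-cis)
Conditions: H2 (50 bar), Rh/Al2O3, i-PrOH, 50 °C; recrystallise
Reagents that add atoms: none
Why: Arene hydrogenation over rhodium adds all six hydrogens from the catalyst face with little C–O hydrogenolysis, so the all-cis meso diol should be the main isomer; the cis relation of the two methyls and of each methyl to its neighbouring oxygen (later C4 methyl/C3 oxygen) is set here.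

Step 2
Reactants: 2 meso-(1R,2S,3R,4S)-2,3-dimethylcyclohexane-1,4-diol
Product: 3 meso-(1R,2S,3R,4S)-2,3-dimethylcyclohexane-1,4-diyl diacetate
Conditions: Ac2O, pyridine, DMAP (cat.), rt
Reagents that add atoms: acetic anhydride, CC(=O)OC(C)=O
Why: Plain O-acylation with nucleophilic catalysis; no stereocentre is touched and the mirror plane is kept.

Step 3
Reactants: 3 meso-(1R,2S,3R,4S)-2,3-dimethylcyclohexane-1,4-diyl diacetate
Product: 4 (1S,2R,3S,4R)-4-hydroxy-2,3-dimethylcyclohexyl acetate
Conditions: Candida antarctica lipase B (immobilised), NaH2PO4/Na2HPO4 buffer (pH 7), t-BuOMe, 30 °C; stop at the monoacetate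
Reagents that add atoms: none
Why: Enzymatic desymmetrisation of a meso diester by enantiotopic-group hydrolysis: the ester on the R-configured carbon should be cleaved, which fixes the absolute configuration of the future C3 and C4; slight over-hydrolysis to 2 should remove the minor enantiomer preferentially.

Step 4
Reactants: 4 (1S,2R,3S,4R)-4-hydroxy-2,3-dimethylcyclohexyl acetate
Product: 5 (1S,2R,3S)-2,3-dimethyl-4-oxocyclohexyl acetate
Conditions: Dess–Martin periodinane, CH2Cl2, rt
Reagents that add atoms: none
Why: Dess–Martin oxidation of the free secondary alcohol; the acetoxy group is γ to the ketone and cannot eliminate, and epimerisation at the α-carbon (future C5) is harmless because that carbon becomes sp2 in step 7.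

Step 5
Reactants: 5 (1S,2R,3S)-2,3-dimethyl-4-oxocyclohexyl acetate; 6 diethyl cyanomethylphosphonate
Product: 7 (1S,2R,3S)-4-[(E)-cyanomethylidene]-2,3-dimethylcyclohexyl acetate
Conditions: NaH, THF, 0 °C → rt
Reagents that add atoms: none
Why: Horner–Wadsworth–Emmons olefination; the small cyano-stabilised phosphonate anion should tolerate the α-branched ketone, and the E/Z ratio or any β,γ-isomer does not matter because all converge in step 7.

Step 6
Reactants: 7 (1S,2R,3S)-4-[(E)-cyanomethylidene]-2,3-dimethylcyclohexyl acetate
Product: 8 (E)-2-[(2S,3R,4S)-4-hydroxy-2,3-dimethylcyclohexylidene]acetaldehyde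
Conditions: i-Bu2AlH (excess), toluene, −78 °C; then 1 M aq. HCl, 0 °C
Reagents that add atoms: water, O
Why: Partial reduction of the nitrile to the aluminated aldimine, hydrolysed on work-up to the enal; the acetate is cleaved reductively as well, which is accepted because the hydroxyl is re-acetylated in step 7.

Step 7
Reactants: 8 (E)-2-[(2S,3R,4S)-4-hydroxy-2,3-dimethylcyclohexylidene]acetaldehyde
Product: 9 (1S,2R)-4-[(E)-2-acetoxyethenyl]-2,3-dimethylcyclohex-3-en-1-yl acetate (ring A dienyl acetate, 3β-acetoxy, 4β-methyl)
Conditions: isopropenyl acetate, p-TsOH (cat.), reflux, acetone distilled off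
Reagents that add atoms: isopropenyl acetate, CC(=C)OC(C)=O
Why: Acid-catalysed enol acetylation under equilibrating conditions (thermodynamic dienol acetate formation), with O-acetylation of the alcohol in the same pot; the conjugated diene with the tetrasubstituted C10=C5 bond and the E enol acetate should be the most stable isomer, and C4 is not enolisable.

Step 8
Reactants: 9 (1S,2R)-4-[(E)-2-acetoxyethenyl]-2,3-dimethylcyclohex-3-en-1-yl acetate; 10 methyl vinyl ketone
Product: 11 7α-acetyl-3β,8α-diacetoxy-4β,5β-dimethyl-Δ9(10)-octalin (endo adduct)
Conditions: 10 (excess), BF3·OEt2 (cat.), CH2Cl2, −78 → −20 °C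
Reagents that add atoms: none
Why: Lewis-acid-catalysed, asynchronous but concerted [4+2] cycloaddition, the known Diels–Alder reaction of 1-acyloxy semicyclic dienes with enones: C5 (the γ-carbon of the dienyl acetate, largest HOMO coefficient) bonds to the β-carbon C6 and the acetoxy-bearing C8 to the α-carbon C7, so ring B closes by [4+2] annulation with the new alkene at C9=C10. The "ortho" regiochemistry follows from the donor at C8, supported by the ring substituent on C10 and opposed only weakly by the alkyl groups on C5. C5 is set by the face of attack: A(1,2) strain between the C5 and C4 methyls holds the C4 methyl pseudoaxial on the β-face while the cis C3 acetoxy group stays equatorial, so 10 approaches the α-face and the angular methyl emerges β, cis to the C4 methyl. C8 follows from the E enol acetate (acetoxy "outside", hence α, trans to the angular methyl) and C7 from the endo orientation of the acetyl group (α, cis to the acetoxy group). Only C5 has to persist, because C8 is oxidised later and C7 is equilibrated later, so endo/exo selectivity is not required. What the step does need is rate at a tetrasubstituted terminus with an "inside" methyl, which is why the enone is activated by a Lewis acid at low temperature.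

Step 9
Reactants: 11 7α-acetyl-3β,8α-diacetoxy-4β,5β-dimethyl-Δ9(10)-octalin
Product: 12 3β,8α-diacetoxy-7α-isopropenyl-4β,5β-dimethyl-Δ9(10)-octalin
Conditions: Zn, CH2Br2, TiCl4, THF/CH2Cl2, 0 °C → rt
Reagents that add atoms: dibromomethane, BrCBr
Why: Non-basic carbonyl methylenation with the zinc/titanium gem-dimetallic methylene reagent: the β-acetoxy ketone should neither eliminate nor epimerise at C7, and the esters are not attacked.

Step 10
Reactants: 12 3β,8α-diacetoxy-7α-isopropenyl-4β,5β-dimethyl-Δ9(10)-octalin
Product: 13 7α-isopropenyl-4β,5β-dimethyl-Δ9(10)-octalin-3β,8α-diol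
Conditions: K2CO3 (cat.), MeOH, rt
Reagents that add atoms: none
Why: Base-catalysed transesterification removes both acetates in one operation; no ketone is present, so nothing can eliminate or epimerise.

Step 11
Reactants: 13 7α-isopropenyl-4β,5β-dimethyl-Δ9(10)-octalin-3β,8α-diol
Product: 14 3β-hydroxy-7α-isopropenyl-4β,5β-dimethyl-Δ9(10)-octalin-8-one
Conditions: MnO2 (excess), CH2Cl2, rt
Reagents that add atoms: none
Why: MnO2 oxidises allylic alcohols selectively, so the C8 hydroxyl should give the enone while the saturated C3 hydroxyl is untouched; the C8 stereocentre is erased here.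

Step 12
Reactants: 14 3β-hydroxy-7α-isopropenyl-4β,5β-dimethyl-Δ9(10)-octalin-8-one; 15 tiglic acid
Product: 16 3α-tigloyloxy-7α-isopropenyl-4β,5β-dimethyl-Δ9(10)-octalin-8-one
Conditions: PPh3, i-PrO2CN=NCO2i-Pr, THF, 0 °C → rt
Reagents that add atoms: none
Why: Mitsunobu esterification: ring A of 14 is a locked chair with the 3β-hydroxyl axial, and its alkoxyphosphonium ion is displaced by tiglate from the open equatorial α-direction (SN2), which inverts C3 and installs the tiglate in one step; C3 is the only hydroxyl in 14.

Step 13
Reactants: 16 3α-tigloyloxy-7α-isopropenyl-4β,5β-dimethyl-Δ9(10)-octalin-8-one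
Product: 17 cis-fused (10β-H) 3α-tigloyloxy-7α-isopropenyl-4β,5β-dimethyldecalin-8-one
Conditions: [(Ph3P)CuH]6, benzene/THF, H2O (2 equiv), rt
Reagents that add atoms: none
Why: Conjugate reduction of the enone by the phosphine-stabilised copper hydride, then protonation of the copper enolate at C9; the C10 hydrogen is expected on the β-face, cis to the angular methyl, as nucleophiles generally add to 10-methyl-Δ1(9)-octal-2-ones and steroidal 4-en-3-ones, because α-face approach is syn-axial to H-2α and H-4α of ring A. The isopropenyl group is inert and the trisubstituted tiglate should react far more slowly than the enone.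

Step 14
Reactants: 17 cis-fused (10β-H) 3α-tigloyloxy-7α-isopropenyl-4β,5β-dimethyldecalin-8-one
Product: 18 cis-fused (10β-H) 3α-tigloyloxy-7β-isopropenyl-4β,5β-dimethyldecalin-8-one
Conditions: DBU (cat.), CH2Cl2, rt
Reagents that add atoms: none
Why: Base-catalysed epimerisation α to the ketone through the enolate: with a cis ring fusion and an α oxygen at C3, only the 7β epimer has the isopropenyl, C4 methyl and C3 ester groups all equatorial, so the equilibrium should lie far toward 18. α-Reprotonation of the dienolate is kinetically preferred over γ-protonation, which should keep the double bond out of conjugation at short reaction time.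

Step 15
Reactants: 18 cis-fused (10β-H) 3α-tigloyloxy-7β-isopropenyl-4β,5β-dimethyldecalin-8-one
Product: 20 9β-hydroxy-3α-tigloyloxy-7β-isopropenyl-4β,5β-dimethyl-cis-decalin-8-one, via potassium enolate 19 (not isolated)
Conditions: KN(SiMe3)2, THF, −78 °C; then 2-(phenylsulfonyl)-3-phenyloxaziridine, −78 °C; aq. NH4Cl
Reagents that add atoms: 2-(phenylsulfonyl)-3-phenyloxaziridine, O=S(=O)(c1ccccc1)N1OC1c1ccccc1
Why: Kinetic deprotonation by the hindered amide at the less substituted α-carbon C9 (the tertiary C7–H gains little allylic activation because A(1,3) strain twists the isopropenyl group out of conjugation), then electrophilic enolate hydroxylation by the N-sulfonyloxaziridine. The α-face of C9 is blocked by C4, which is axial on ring B, so oxygen should enter from the β-face and give the equatorial 9β-alcohol.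

Step 16
Reactants: 20 9β-hydroxy-3α-tigloyloxy-7β-isopropenyl-4β,5β-dimethyl-cis-decalin-8-one; 21 senecioic acid
Product: 22 CNP0375730.1 (3α-tigloyloxy-9β-senecioyloxy-7β-isopropenyl-4β,5β-dimethyl-cis-decalin-8-one)
Conditions: DCC, DMAP (cat.), CH2Cl2, 0 °C → rt
Reagents that add atoms: none
Why: Steglich esterification of the equatorial α-ketol; carbodiimide activation without a stoichiometric amine avoids the vinylketene that would deconjugate the senecioyl group and avoids enolising the α-acyloxy ketone, so no stereocentre is touched.

Compound list

1 | 2,3-dimethylhydroquinone | Cc1c(O)ccc(O)c1C | starting material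
2 | meso-(1R,2S,3R,4S)-2,3-dimethylcyclohexane-1,4-diol (all-cis) | O[C@H]1[C@@H](C)[C@@H](C)[C@@H](O)CC1 | intermediate
3 | meso-(1R,2S,3R,4S)-2,3-dimethylcyclohexane-1,4-diyl diacetate | CC(=O)O[C@H]1[C@@H](C)[C@@H](C)[C@@H](OC(C)=O)CC1 | intermediate
4 | (1S,2R,3S,4R)-4-hydroxy-2,3-dimethylcyclohexyl acetate | O[C@H]1[C@@H](C)[C@@H](C)[C@@H](OC(C)=O)CC1 | intermediate
5 | (1S,2R,3S)-2,3-dimethyl-4-oxocyclohexyl acetate | O=C1[C@@H](C)[C@@H](C)[C@@H](OC(C)=O)CC1 | intermediate
6 | diethyl cyanomethylphosphonate | CCOP(=O)(CC#N)OCC | starting material
7 | (1S,2R,3S)-4-[(E)-cyanomethylidene]-2,3-dimethylcyclohexyl acetate | N#C/C=C1/[C@@H](C)[C@@H](C)[C@@H](OC(C)=O)CC1 | intermediate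
8 | (E)-2-[(2S,3R,4S)-4-hydroxy-2,3-dimethylcyclohexylidene]acetaldehyde | O=C/C=C1/[C@@H](C)[C@@H](C)[C@@H](O)CC1 | intermediate
9 | (1S,2R)-4-[(E)-2-acetoxyethenyl]-2,3-dimethylcyclohex-3-en-1-yl acetate (ring A dienyl acetate) | CC(=O)O/C=C/C1=C(C)[C@@H](C)[C@@H](OC(C)=O)CC1 | intermediate
10 | methyl vinyl ketone | CC(=O)C=C | starting material
11 | 7α-acetyl-3β,8α-diacetoxy-4β,5β-dimethyl-Δ9(10)-octalin (endo adduct) | CC(=O)[C@@H]1C[C@@]2(C)C(=C[C@@H]1OC(C)=O)CC[C@H](OC(C)=O)[C@@H]2C | intermediate
12 | 3β,8α-diacetoxy-7α-isopropenyl-4β,5β-dimethyl-Δ9(10)-octalin | C=C(C)[C@@H]1C[C@@]2(C)C(=C[C@@H]1OC(C)=O)CC[C@H](OC(C)=O)[C@@H]2C | intermediate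
13 | 7α-isopropenyl-4β,5β-dimethyl-Δ9(10)-octalin-3β,8α-diol | C=C(C)[C@@H]1C[C@@]2(C)C(=C[C@@H]1O)CC[C@H](O)[C@@H]2C | intermediate
14 | 3β-hydroxy-7α-isopropenyl-4β,5β-dimethyl-Δ9(10)-octalin-8-one | C=C(C)[C@@H]1C[C@@]2(C)C(=CC1=O)CC[C@H](O)[C@@H]2C | intermediate
15 | tiglic acid ((E)-2-methylbut-2-enoic acid) | C/C=C(\C)C(=O)O | starting material
16 | 3α-tigloyloxy-7α-isopropenyl-4β,5β-dimethyl-Δ9(10)-octalin-8-one | C=C(C)[C@@H]1C[C@@]2(C)C(=CC1=O)CC[C@@H](OC(=O)/C(C)=C/C)[C@@H]2C | intermediate
17 | cis-fused (10β-H) 3α-tigloyloxy-7α-isopropenyl-4β,5β-dimethyldecalin-8-one | C=C(C)[C@@H]1C[C@@]2(C)[C@H](CC[C@@H](OC(=O)/C(C)=C/C)[C@@H]2C)CC1=O | intermediate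
18 | cis-fused (10β-H) 3α-tigloyloxy-7β-isopropenyl-4β,5β-dimethyldecalin-8-one | C=C(C)[C@H]1C[C@@]2(C)[C@H](CC[C@@H](OC(=O)/C(C)=C/C)[C@@H]2C)CC1=O | intermediate
19 | potassium Δ8(9)-enolate of 18 | [K+].C=C(C)[C@H]1C[C@@]2(C)[C@H](CC[C@@H](OC(=O)/C(C)=C/C)[C@@H]2C)C=C1[O-] | intermediate
20 | 9β-hydroxy-3α-tigloyloxy-7β-isopropenyl-4β,5β-dimethyl-cis-decalin-8-one | C=C(C)[C@H]1C[C@@]2(C)[C@H](CC[C@@H](OC(=O)/C(C)=C/C)[C@@H]2C)[C@@H](O)C1=O | intermediate
21 | senecioic acid (3-methylbut-2-enoic acid) | CC(C)=CC(=O)O | starting material
22 | CNP0375730.1 | C=C(C)[C@H]1C[C@@]2(C)[C@H](CC[C@@H](OC(=O)/C(C)=C/C)[C@@H]2C)[C@@H](OC(=O)C=C(C)C)C1=O | target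

Total step count: 16. Longest linear sequence: 16 steps from 1 (6, 10, 15 and 21 are purchased).

Least certain steps

Step 8 (key step). The most likely failure is a slow cycloaddition at the tetrasubstituted terminus with its "inside" methyl. Lewis-acid-induced ionisation of the enol and allylic acetates and polymerisation of 10 could then outrun it. Facial selectivity may also erode, because α-face attack builds a 1,3-diaxial contact between the C3 acetoxy group and the emerging angular methyl. The fallback is a more electron-rich diene that reacts without a Lewis acid. From 9, MeLi cleaves both acetates to the regiodefined lithium dienolate, and t-BuMe2SiCl gives the bis-silyl diene F1. Heating with 10 in toluene (or high pressure) gives the 8α-silyloxy adduct F2. The same Zn/CH2Br2/TiCl4 methylenation gives the isopropenyl bis-silyl ether F3, and Bu4NF returns the route at 13.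

Step 3. The most likely failure is weak discrimination between the two enantiotopic esters, each flanked by a methyl-bearing carbon, or over-hydrolysis to 2. The fallback is a non-enzymatic oxidative desymmetrisation. From 2, a chiral Cp*Ir[trans-TsNCHPhCHPhNH]-type catalyst (the enantiomer that delivers F4 being chosen by trial) under air oxidises the R-configured carbinol (asymmetric Oppenauer-type oxidation) to the hydroxy ketone F4. Acetylation (Ac2O, pyridine) returns the route at 5.

Step 7. The most likely failure is enolisation toward C1 instead of C5, giving the isomeric and more reactive trisubstituted diene, along with Z enol acetate. The fallback builds the C10=C5 alkene first as an isolable intermediate. From 5, Tf2O and 2,6-di-tert-butyl-4-methylpyridine give the tetrasubstituted enol triflate F5 (regioisomers separable). Pd(PPh3)4-catalysed Negishi-type coupling with the Reformatsky reagent BrZnCH2CO2Et gives the β,γ-unsaturated ester F6. i-Bu2AlH at −78 °C gives the hydroxy aldehyde F7. Kinetic O-acetylation of its dienolate and of the alcohol (Ac2O, Et3N, DMAP) returns the route at 9.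

Step 12. The most likely failure is elimination of the axial alkoxyphosphonium ion (antiperiplanar H-2α and H-4α, relief of the contact with the angular methyl) in competition with substitution, made worse by the modest acidity of tiglic acid. The fallback separates inversion from tigloylation. From 14, Mitsunobu reaction with the more acidic 4-nitrobenzoic acid gives the 3α-(4-nitrobenzoate) F8. Methanolysis (K2CO3, MeOH) gives the 3α-alcohol F9. Yamaguchi esterification with 15 (retention) returns the route at 16.

Step 13. The most likely failure is hydride delivery to the α-face of C10 (trans-fused ketone), or sluggish reduction of the β,β-disubstituted enone with competing attack on the tiglate. The fallback delivers the hydrogen intramolecularly. From 16, LiBH(s-Bu)3 reduces the ketone from the β-face (as with steroidal 4-en-3-ones) to the 8α-allylic alcohol F10. A metal-hydride-catalysed redox isomerisation ([Ir(cod)(PCy3)(py)]PF6 activated with H2, then purged) moves H-8, which is β, suprafacially to C10 and returns the route at 17.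

Step 15. The most likely failure is deprotonation at the allylic C7–H instead of C9, leading to hydroxylation at C7 or migration of the double bond. The fallback takes its regiocontrol from a hydrazone. From 18, Me2NNH2 (AcOH cat.) gives the N,N-dimethylhydrazone F11. LiN(i-Pr)2 deprotonates hydrazones at the less substituted α-carbon, and the same oxaziridine gives the 9β-hydroxy hydrazone F12. Hydrolysis with aqueous CuCl2 returns the route at 20.

Further compounds

F1 | step 8 | (E)-1-(tert-butyldimethylsilyloxy)diene of ring A with 3β-tert-butyldimethylsilyloxy group (bis-silyl analogue of 9) | CC(C)(C)[Si](C)(C)O/C=C/C1=C(C)[C@@H](C)[C@@H](O[Si](C)(C)C(C)(C)C)CC1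
F2 | step 8 | 7α-acetyl-3β,8α-bis(tert-butyldimethylsilyloxy)-4β,5β-dimethyl-Δ9(10)-octalin | CC(=O)[C@@H]1C[C@@]2(C)C(=C[C@@H]1O[Si](C)(C)C(C)(C)C)CC[C@H](O[Si](C)(C)C(C)(C)C)[C@@H]2C
F3 | step 8 | 3β,8α-bis(tert-butyldimethylsilyloxy)-7α-isopropenyl-4β,5β-dimethyl-Δ9(10)-octalin | C=C(C)[C@@H]1C[C@@]2(C)C(=C[C@@H]1O[Si](C)(C)C(C)(C)C)CC[C@H](O[Si](C)(C)C(C)(C)C)[C@@H]2C
F4 | step 3 | (2S,3R,4S)-4-hydroxy-2,3-dimethylcyclohexanone | O=C1[C@@H](C)[C@@H](C)[C@@H](O)CC1
F5 | step 7 | (1S,2R)-2,3-dimethyl-4-(trifluoromethanesulfonyloxy)cyclohex-3-en-1-yl acetate | FC(F)(F)S(=O)(=O)OC1=C(C)[C@@H](C)[C@@H](OC(C)=O)CC1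
F6 | step 7 | ethyl 2-[(3R,4S)-4-acetoxy-2,3-dimethylcyclohex-1-en-1-yl]acetate | CCOC(=O)CC1=C(C)[C@@H](C)[C@@H](OC(C)=O)CC1
F7 | step 7 | 2-[(3R,4S)-4-hydroxy-2,3-dimethylcyclohex-1-en-1-yl]acetaldehyde | O=CCC1=C(C)[C@@H](C)[C@@H](O)CC1
F8 | step 12 | 3α-(4-nitrobenzoyloxy)-7α-isopropenyl-4β,5β-dimethyl-Δ9(10)-octalin-8-one | C=C(C)[C@@H]1C[C@@]2(C)C(=CC1=O)CC[C@@H](OC(=O)c3ccc(cc3)[N+](=O)[O-])[C@@H]2C
F9 | step 12 | 3α-hydroxy-7α-isopropenyl-4β,5β-dimethyl-Δ9(10)-octalin-8-one | C=C(C)[C@@H]1C[C@@]2(C)C(=CC1=O)CC[C@@H](O)[C@@H]2C
F10 | step 13 | 3α-tigloyloxy-7α-isopropenyl-4β,5β-dimethyl-Δ9(10)-octalin-8α-ol | C=C(C)[C@@H]1C[C@@]2(C)C(=C[C@@H]1O)CC[C@@H](OC(=O)/C(C)=C/C)[C@@H]2C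
F11 | step 15 | N,N-dimethylhydrazone of 18 (dimethylamino group syn to C9) | C=C(C)[C@H]1C[C@@]2(C)[C@H](CC[C@@H](OC(=O)/C(C)=C/C)[C@@H]2C)C/C1=N\N(C)C
F12 | step 15 | 9β-hydroxy N,N-dimethylhydrazone of 18 | C=C(C)[C@H]1C[C@@]2(C)[C@H](CC[C@@H](OC(=O)/C(C)=C/C)[C@@H]2C)[C@@H](O)/C1=N\N(C)C
A1 | alternative 1 | bridged dienyl carbinol: 3,3-dimethoxy-5,6-dimethyl-2-(3-methylbuta-1,3-dien-2-yl)bicyclo[2.2.2]oct-5-en-2-ol, dienyl group syn to the ring alkene | C=C(C)C(=C)[C@@]1(O)[C@@H]2CC[C@@H](C(C)=C2C)C1(OC)OC
A2 | alternative 1 | cis-fused 9,9-dimethoxy-eremophila-3,11-dien-8-one | C=C(C)[C@H]1C[C@@]2(C)[C@H](CCC=C2C)C(OC)(OC)C1=O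
A3 | alternative 2 | 2-methoxy-5-methyl-1,4-benzoquinone | COC1=CC(=O)C(C)=CC1=O
A4 | alternative 2 | (Z)-tert-butyldimethyl(penta-1,3-dien-3-yloxy)silane | C=C/C(O[Si](C)(C)C(C)(C)C)=C/C
A5 | alternative 2 | cis-fused enedione adduct with C8 methoxy, C3 silyl enol ether and 4α-methyl | COC1=CC(=O)[C@]2(C)[C@H](C)C(O[Si](C)(C)C(C)(C)C)=CC[C@@H]2C1=O
A6 | alternative 3 | (R)-5-[3-hydroxy-2-(methoxymethoxy)-6-methylphenyl]-3-oxopentan-2-yl methanesulfonate | Cc1ccc(O)c(OCOC)c1CCC(=O)[C@@H](C)OS(C)(=O)=O
A7 | alternative 3 | bicyclic dienone with C3 ketone, cis C4/C5 methyls and C9 methoxymethyl enol ether | O=C1C=C[C@@]2(C)C(CCC(=O)[C@@H]2C)=C1OCOC
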